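**Retrosynthetic overview**

1. GA2 ⇐ benzyl ester 23 ⇐ 3-ketone 22 (hindered hydride sets 3β-OH) ⇐ ring D closed last by ketyl–olefin cyclisation (C13–C16) of methyl ketone 20.
2. Ring A ⇐ intramolecular lactone aldol (C3–C4) of keto aldehyde 19; lactone ⇐ intramolecular Michael addition (C4–C5) of propanoate 17; C10–C1 ⇐ Grignard addition to enone 12.
3. Ring B ⇐ aldol condensation (C5=C6) within cycloadduct 9.
4. Ring C ⇐ catalytic enantioselective Diels–Alder reaction of butadiene with the acyclic ene-dione keto ester 7 (sets quaternary C8); 7 ⇐ oxalate-derived ylide + methylglyoxal.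
5. Ring order: C, B, lactone, A, D; every later stereocentre is relayed from C8.

Assumption: GA2 is the short name of the target gibberellin, positions are given in gibberellane numbering (C1 to C19), and a sequence run in one flask without intermediate work-up counts as one step.

**Route**

Step 1
Reactants: 1 2-(2-bromoethyl)-2-methyl-1,3-dioxolane
Product: 2 triphenyl[2-(2-methyl-1,3-dioxolan-2-yl)ethyl]phosphonium bromide
Conditions: PPh3 (1.05 equiv), MeCN, reflux, 24 h
Reagents that add atoms: triphenylphosphine, c1ccc(cc1)P(c1ccccc1)c1ccccc1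
Why: SN2 quaternisation of the primary bromide by the phosphine (phosphonium salt formation) under neutral conditions that leave the ketal intact; no stereocentre is formed.

Step 2
Reactants: 2 triphenyl[2-(2-methyl-1,3-dioxolan-2-yl)ethyl]phosphonium bromide; 3 dibenzyl oxalate
Product: 5 benzyl 4-(2-methyl-1,3-dioxolan-2-yl)-2-oxo-3-(triphenyl-λ5-phosphanylidene)butanoate, via phosphonium ylide 4 (not isolated)
Conditions: NaN(SiMe3)2 (1.0 equiv), THF, −78 → 0 °C; then 3 (1.5 equiv), −78 → 25 °C
Reagents that add atoms: none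
Why: C-acylation of a non-stabilised phosphorus ylide by the activated oxalate ester, after which the released benzyloxide deprotonates the acylphosphonium ion to the keto-stabilised ylide, which is inert to further acylation; no stereocentre is formed.

Step 3
Reactants: 5 benzyl 4-(2-methyl-1,3-dioxolan-2-yl)-2-oxo-3-(triphenyl-λ5-phosphanylidene)butanoate; 6 methylglyoxal (2-oxopropanal)
Product: 7 benzyl (3E)-3-[(2-methyl-1,3-dioxolan-2-yl)methyl]-2,5-dioxohex-3-enoate
Conditions: 6 (40 % in H2O, 3 equiv), CH2Cl2, 40 °C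
Reagents that add atoms: none
Why: Wittig olefination of the aldehyde carbonyl of the keto aldehyde by the stabilised ylide, which is E-selective (acetyl trans to the keto ester) and still creates no stereocentre.

Step 4
Reactants: 7 benzyl (3E)-3-[(2-methyl-1,3-dioxolan-2-yl)methyl]-2,5-dioxohex-3-enoate; 8 buta-1,3-diene
Product: 9 benzyl 2-[(1R,6S)-6-acetyl-1-[(2-methyl-1,3-dioxolan-2-yl)methyl]cyclohex-3-en-1-yl]-2-oxoacetate (acetyl trans to the oxoacetyl group)
Conditions: (S)-3,3-diphenyl-1-(o-tolyl)tetrahydro-1H,3H-pyrrolo[1,2-c][1,3,2]oxazaborole (20 mol %), HNTf2 (18 mol %), 8 (10 equiv), CH2Cl2, −78 → −40 °C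
Reagents that add atoms: none
Why: Proposed new method: an enantioselective Diels–Alder reaction of parent butadiene with an acyclic 2-substituted ene-1,4-dione carrying an α-keto ester, catalysed by a triflimide-activated chiral oxazaborolidine (a metal-free boron Lewis acid), in which the cationic boron binds the most Lewis-basic carbonyl (the acetyl C=O) syn to the vinylic C9–H (C–H···O contact of the usual enone binding model), the α-keto ester keeps the LUMO low enough for an unactivated diene, and the diene adds to the alkene face away from the aryl wall so that the quaternary C8 is set as (R) while C9 is formed trans and corrected in step 5; the closest known reaction type is the oxazaborolidinium-catalysed Diels–Alder reaction of butadiene with 2-substituted 1,4-benzoquinones, fumarates and α-substituted enals, which has not been shown for this triacyl alkene class or for a quaternary centre next to an α-keto ester.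

Step 5
Reactants: 9 benzyl 2-[(1R,6S)-6-acetyl-1-[(2-methyl-1,3-dioxolan-2-yl)methyl]cyclohex-3-en-1-yl]-2-oxoacetate
Product: 12 benzyl (3aR,7aR)-3a-[(2-methyl-1,3-dioxolan-2-yl)methyl]-1-oxo-3a,4,7,7a-tetrahydro-1H-indene-3-carboxylate, via cis-diketone 10 (not isolated), via aldol adduct 11 (not isolated)
Conditions: DBU (0.5 equiv), toluene, 60 °C
Reagents that add atoms: none
Why: intramolecular aldol condensation in which base first epimerises the ketone α-centre C9, the methyl ketone enolate (C5) then adds to the neighbouring α-keto ester carbonyl (C6) and E1cB loss of water gives the ring B cyclopentenone; the cis ring fusion (H9 cis to the C8 side chain) is the thermodynamic outcome and C8 is untouched.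

Step 6
Reactants: 12 benzyl (3aR,7aR)-3a-[(2-methyl-1,3-dioxolan-2-yl)methyl]-1-oxo-3a,4,7,7a-tetrahydro-1H-indene-3-carboxylate; 13 2-(2-bromoethyl)-1,3-dioxolane; 14 propanoic anhydride
Product: 17 benzyl (3aR,7aR)-1-[2-(1,3-dioxolan-2-yl)ethyl]-3a-[(2-methyl-1,3-dioxolan-2-yl)methyl]-1-(propanoyloxy)-3a,4,7,7a-tetrahydro-1H-indene-3-carboxylate (10α-O; 10β side chain), via Grignard reagent 15 (not isolated), via magnesium alkoxide 16 (not isolated)
Conditions: 13 (2.0 equiv), Mg, THF, 25 °C; then 12, LaCl3·2LiCl (0.3 equiv), THF, −78 °C; then 14 (3 equiv), DMAP (0.1 equiv), −78 → 0 °C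
Reagents that add atoms: none
Why: Grignard 1,2-addition to the ring B ketone from the convex face (the face of H9, anti to the C9–C11 bond and ring C), which sets C10 with oxygen on the ring C face, followed by acylation of the tertiary alkoxide in the same flask.

Step 7
Reactants: 17 the C10 propanoate
Product: 19 lactone keto aldehyde (19,10-lactone; C10 3-oxopropyl; C8 acetonyl; benzyl ester 6β; C4 epimers), via Michael lactone 18 (not isolated)
Conditions: KN(SiMe3)2 (1.1 equiv), THF, −78 → −20 °C; t-BuOH (3 equiv), 0 °C, 1 h; then 2 M aq. HCl, 25 °C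
Reagents that add atoms: water, O
Why: intramolecular Michael addition (5-exo-trig) of the propanoate enolate to C5 of the unsaturated ester, delivered from the face of the ester oxygen so that the cis-fused γ-lactone and H5β result, with KOt-Bu/t-BuOH equilibrating C6 to the ester trans to C4, after which aqueous acid hydrolyses both dioxolanes.

Step 8
Reactants: 19 lactone keto aldehyde
Product: 20 ring D seco GA2 benzyl ester (rings A, B, C and lactone complete; C8 acetonyl; C12=C13; 3-OH as 3α/3β mixture)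
Conditions: KOt-Bu (0.3 equiv), t-BuOH–THF 1:1, 0.01 M, 0 → 25 °C
Reagents that add atoms: none
Why: intramolecular aldol reaction of the lactone enolate with the C3 aldehyde closes ring A, and because the aldehyde tether from C10 can reach only one enolate face the quaternary C4 is fixed, while C3 forms as an epimer mixture (equatorial 3α expected to dominate) that is corrected in steps 10 and 11.

Step 9
Reactants: 20 ring D seco GA2 benzyl ester
Product: 21 GA2 benzyl ester as 3-epimer mixture (16-OH syn to C14)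
Conditions: SmI2 (3 equiv), HMPA (12 equiv), t-BuOH (2 equiv), THF, 0 → 25 °C
Reagents that add atoms: none
Why: samarium diiodide ketyl–olefin cyclisation (5-exo-trig radical addition of the C16 ketyl to C13 of the ring C alkene) closes ring D, with the bulky O–Sm group anti to the C13–C12 bond (exo, syn to C14) and the methyl endo, C13 fixed by the tether, and the C12 radical reduced and protonated.

Step 10
Reactants: 21 GA2 benzyl ester as 3-epimer mixture
Product: 22 3-oxo GA2 benzyl ester
Conditions: Dess–Martin periodinane (1.5 equiv), CH2Cl2, 25 °C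
Reagents that add atoms: none
Why: Dess–Martin oxidation of the secondary alcohol converges both C3 epimers on one ketone under neutral conditions, while the tertiary 16-OH and the non-enolisable β-keto lactone are inert.

Step 11
Reactants: 22 3-oxo GA2 benzyl ester
Product: 23 GA2 benzyl ester
Conditions: K[(s-Bu)3BH] (2.5 equiv), THF, −78 °C; AcOH quench at −78 °C
Reagents that add atoms: none
Why: hindered trialkylborohydride reduction in which hydride approaches the 3-ketone along the equatorial trajectory from the lactone side to give the axial 3β-alcohol, quenched cold to avoid retro-aldol opening.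

Step 12
Reactants: 23 GA2 benzyl ester
Product: 24 GA2 (the target gibberellin)
Conditions: H2 (1 atm), Pd/C (10 wt %), EtOAc, 25 °C
Reagents that add atoms: none
Why: hydrogenolysis of the benzyl ester under neutral conditions, so the base-sensitive 3β-hydroxy lactone is not epimerised and no other group is reducible.

**Compound list**

1 | 2-(2-bromoethyl)-2-methyl-1,3-dioxolane | CC1(CCBr)OCCO1 | starting material
2 | triphenyl[2-(2-methyl-1,3-dioxolan-2-yl)ethyl]phosphonium bromide | CC1(CC[P+](c2ccccc2)(c2ccccc2)c2ccccc2)OCCO1.[Br-] | intermediate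
3 | dibenzyl oxalate | O=C(OCc1ccccc1)C(=O)OCc1ccccc1 | starting material
4 | triphenyl[2-(2-methyl-1,3-dioxolan-2-yl)ethylidene]-λ5-phosphane (ylide, not isolated) | CC1(CC=P(c2ccccc2)(c2ccccc2)c2ccccc2)OCCO1 | intermediate
5 | benzyl 4-(2-methyl-1,3-dioxolan-2-yl)-2-oxo-3-(triphenyl-λ5-phosphanylidene)butanoate | CC1(CC(=P(c2ccccc2)(c2ccccc2)c2ccccc2)C(=O)C(=O)OCc2ccccc2)OCCO1 | intermediate
6 | methylglyoxal (2-oxopropanal) | CC(=O)C=O | starting material
7 | benzyl (3E)-3-[(2-methyl-1,3-dioxolan-2-yl)methyl]-2,5-dioxohex-3-enoate | CC(=O)/C=C(/C(=O)C(=O)OCc1ccccc1)CC1(C)OCCO1 | intermediate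
8 | buta-1,3-diene | C=CC=C | starting material
9 | benzyl 2-[(1R,6S)-6-acetyl-1-[(2-methyl-1,3-dioxolan-2-yl)methyl]cyclohex-3-en-1-yl]-2-oxoacetate (acetyl trans to oxoacetyl) | CC(=O)[C@H]1CC=CC[C@]1(CC2(C)OCCO2)C(=O)C(=O)OCc3ccccc3 | intermediate
10 | benzyl 2-[(1R,6R)-6-acetyl-1-[(2-methyl-1,3-dioxolan-2-yl)methyl]cyclohex-3-en-1-yl]-2-oxoacetate (cis-diketone, not isolated) | CC(=O)[C@@H]1CC=CC[C@]1(CC2(C)OCCO2)C(=O)C(=O)OCc3ccccc3 | intermediate
11 | benzyl (3aR,7aR)-3-hydroxy-3a-[(2-methyl-1,3-dioxolan-2-yl)methyl]-1-oxo-2,3,3a,4,7,7a-hexahydro-1H-indene-3-carboxylate (aldol adduct, carbinol centre undefined, not isolated) | O=C1CC(O)(C(=O)OCc2ccccc2)[C@@]3(CC4(C)OCCO4)CC=CC[C@@H]13 | intermediate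
12 | benzyl (3aR,7aR)-3a-[(2-methyl-1,3-dioxolan-2-yl)methyl]-1-oxo-3a,4,7,7a-tetrahydro-1H-indene-3-carboxylate (cis-fused) | O=C1C=C(C(=O)OCc2ccccc2)[C@@]3(CC4(C)OCCO4)CC=CC[C@@H]13 | intermediate
13 | 2-(2-bromoethyl)-1,3-dioxolane | BrCCC1OCCO1 | starting material
14 | propanoic anhydride | CCC(=O)OC(=O)CC | starting material
15 | [2-(1,3-dioxolan-2-yl)ethyl]magnesium bromide (not isolated) | Br[Mg]CCC1OCCO1 | intermediate
16 | bromomagnesium alkoxide of benzyl (3aR,7aR)-1-[2-(1,3-dioxolan-2-yl)ethyl]-1-hydroxy-3a-[(2-methyl-1,3-dioxolan-2-yl)methyl]-3a,4,7,7a-tetrahydro-1H-indene-3-carboxylate (O on the ring C face, not isolated) | Br[Mg]O[C@@]1(CCC2OCCO2)C=C(C(=O)OCc2ccccc2)[C@@]2(CC3(C)OCCO3)CC=CC[C@@H]12 | intermediate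
17 | benzyl (3aR,7aR)-1-[2-(1,3-dioxolan-2-yl)ethyl]-3a-[(2-methyl-1,3-dioxolan-2-yl)methyl]-1-(propanoyloxy)-3a,4,7,7a-tetrahydro-1H-indene-3-carboxylate (propanoyloxy on the ring C face, side chain on the H9 face) | CCC(=O)O[C@@]1(CCC2OCCO2)C=C(C(=O)OCc2ccccc2)[C@@]2(CC3(C)OCCO3)CC=CC[C@@H]12 | intermediate
18 | Michael lactone: cis-fused 19,10-γ-lactone with H5β, 6β-benzyl ester, C4 methyl as epimer mixture, C10 2-(1,3-dioxolan-2-yl)ethyl, C8 (2-methyl-1,3-dioxolan-2-yl)methyl, C12=C13 (not isolated) | CC1C(=O)O[C@]2(CCC3OCCO3)[C@@H]3CC=CC[C@]3(CC4(C)OCCO4)[C@@H](C(=O)OCc4ccccc4)[C@H]12 | intermediate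
19 | lactone keto aldehyde: as 18 with C10 3-oxopropyl and C8 2-oxopropyl (C4 epimer mixture) | CC1C(=O)O[C@]2(CCC=O)[C@@H]3CC=CC[C@]3(CC(C)=O)[C@@H](C(=O)OCc4ccccc4)[C@H]12 | intermediate
20 | ring D seco GA2 benzyl ester: rings A, B, C and 19,10-lactone as in GA2, C8 2-oxopropyl, C12=C13, 3-OH as 3α/3β mixture | C[C@@]12C(=O)O[C@]3(CCC1O)[C@@H]1CC=CC[C@]1(CC(C)=O)[C@@H](C(=O)OCc4ccccc4)[C@@H]32 | intermediate
21 | GA2 benzyl ester as 3-epimer mixture (16-OH syn to C14, 17-methyl endo) | C[C@@]12C(=O)O[C@]3(CCC1O)[C@@H]1CC[C@@H]4C[C@]1(C[C@@]4(C)O)[C@@H](C(=O)OCc5ccccc5)[C@@H]32 | intermediate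
22 | 3-oxo GA2 benzyl ester | C[C@@]12C(=O)O[C@]3(CCC1=O)[C@@H]1CC[C@@H]4C[C@]1(C[C@@]4(C)O)[C@@H](C(=O)OCc5ccccc5)[C@@H]32 | intermediate
23 | GA2 benzyl ester | C[C@@]12C(=O)O[C@]3(CC[C@@H]1O)[C@@H]1CC[C@@H]4C[C@]1(C[C@@]4(C)O)[C@@H](C(=O)OCc5ccccc5)[C@@H]32 | intermediate
24 | GA2, the target gibberellin (19,10-lactone, 6β-carboxylic acid, 3β-OH, 16-OH syn to C14 with 16-methyl) | C[C@@]12C(=O)O[C@]3(CC[C@@H]1O)[C@@H]1CC[C@@H]4C[C@]1(C[C@@]4(C)O)[C@@H](C(=O)O)[C@@H]32 | target

**Step count and risks**

Total step count: 12. Longest linear sequence: 12 steps (1 → 24); 3, 6, 8, 13 and 14 enter as bought materials.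

Stereocentres: C8 in step 4, C9 in step 5, C10 in step 6, C5 and C6 in step 7, C4 in step 8, C13 and C16 in step 9, C3 in step 11.

The three steps most likely to fail:

Step 4 (the proposed new cycloaddition). The dioxolane and the three carbonyl groups may compete for the boron centre, an uncatalysed background reaction may erode the ee, and the sense of induction is only predicted from the enone binding model; if the (1S,6R) adduct forms, the (R)-catalyst is used instead. The fallback uses known chemistry and replaces asymmetric catalysis by a racemic cycloaddition plus resolution. It sets out from 7 and 8: heating in toluene at 110 °C in a sealed tube gives the racemate, that is 9 together with its mirror image ent-adduct F1. DBU in toluene as in step 5 then gives 12 together with ent-enone F2. Preparative supercritical-fluid chromatography on an amylose carbamate chiral stationary phase removes F2, and the route is rejoined at 12.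

Step 6 (functionalised Grignard addition with acylation in the same flask). Enolisation of the hindered enone, a poor facial ratio or incomplete acylation of the tertiary alkoxide are possible. The fallback changes how C1 to C3 are brought in and sets out from 12. Allylmagnesium bromide in THF at −78 °C gives the tertiary allyl carbinol F3. Propanoic anhydride, Et3N and DMAP give its propanoate F4. KN(SiMe3)2 then t-BuOH, with an AcOH quench, closes the allyl lactone F5. 9-BBN followed by NaBO3·4H2O hydroborates only the terminal alkene and gives the primary alcohol F6. Dess–Martin periodinane gives the ketal aldehyde F7, and 2 M aq. HCl in THF removes the remaining ketal, so the route is rejoined at 19.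

Step 9 (ketyl–olefin cyclisation onto an unactivated ring alkene late in the route). Simple ketone reduction or slow cyclisation could win. The fallback replaces the radical closure by a Heck cyclisation followed by separate hydration and alkene reduction, and sets out from 18, isolated by ending step 7 with an AcOH quench instead of the acid stage. PPTS in THF–H2O at 25 °C cleaves only the more labile ketone ketal and gives the methyl ketone acetal F8. KN(SiMe3)2 then PhNTf2 in THF at −78 °C gives the terminal enol triflate F9. Pd(OAc)2 (10 mol %), PPh3 (20 mol %) and Ag2CO3 (1.5 equiv) in MeCN at 70 °C effect an intramolecular Heck reaction: zerovalent palladium inserts into the C16–OTf bond, 5-exo syn-carbopalladation reaches C13 and β-hydride elimination towards C11 gives the 11-ene 16-methylene acetal F10. Mn(dpm)3 (cat.), PhSiH3 and O2 in i-PrOH at 0 °C, then P(OEt)3, hydrate only the 1,1-disubstituted exocyclic alkene, from the exo face, to the 16-hydroxy 11-ene acetal F11. Diimide (2-nitrobenzenesulfonohydrazide, Et3N, CH2Cl2, 25 °C) saturates the C11=C12 bond without touching the benzyl ester and gives the 16-hydroxy acetal F12. Catalytic HCl in aqueous THF gives the hydroxy aldehyde F13, and KOt-Bu in t-BuOH–THF as in step 8 closes ring A, so the route is rejoined at 21.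

Further compounds
F1 | step 4 | benzyl 2-[(1S,6R)-6-acetyl-1-[(2-methyl-1,3-dioxolan-2-yl)methyl]cyclohex-3-en-1-yl]-2-oxoacetate (ent-adduct, formed 1:1 with 9) | CC(=O)[C@@H]1CC=CC[C@@]1(CC2(C)OCCO2)C(=O)C(=O)OCc3ccccc3
F2 | step 4 | benzyl (3aS,7aS)-3a-[(2-methyl-1,3-dioxolan-2-yl)methyl]-1-oxo-3a,4,7,7a-tetrahydro-1H-indene-3-carboxylate (ent-enone) | O=C1C=C(C(=O)OCc2ccccc2)[C@]3(CC4(C)OCCO4)CC=CC[C@H]13
F3 | step 6 | benzyl (3aR,7aR)-1-allyl-1-hydroxy-3a-[(2-methyl-1,3-dioxolan-2-yl)methyl]-3a,4,7,7a-tetrahydro-1H-indene-3-carboxylate (tertiary allyl carbinol, OH on the ring C face) | C=CC[C@]1(O)C=C(C(=O)OCc2ccccc2)[C@@]2(CC3(C)OCCO3)CC=CC[C@@H]12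
F4 | step 6 | propanoate of F3 | CCC(=O)O[C@@]1(CC=C)C=C(C(=O)OCc2ccccc2)[C@@]2(CC3(C)OCCO3)CC=CC[C@@H]12
F5 | step 6 | allyl lactone: as 18 with C10 allyl (C4 epimer mixture) | CC1C(=O)O[C@]2(CC=C)[C@@H]3CC=CC[C@]3(CC4(C)OCCO4)[C@@H](C(=O)OCc4ccccc4)[C@H]12
F6 | step 6 | primary alcohol: as F5 with C10 3-hydroxypropyl | CC1C(=O)O[C@]2(CCCO)[C@@H]3CC=CC[C@]3(CC4(C)OCCO4)[C@@H](C(=O)OCc4ccccc4)[C@H]12
F7 | step 6 | ketal aldehyde: as F5 with C10 3-oxopropyl, C16 ketal intact | CC1C(=O)O[C@]2(CCC=O)[C@@H]3CC=CC[C@]3(CC4(C)OCCO4)[C@@H](C(=O)OCc4ccccc4)[C@H]12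
F8 | step 9 | methyl ketone acetal: as 18 with C8 2-oxopropyl, C3 acetal intact | CC1C(=O)O[C@]2(CCC3OCCO3)[C@@H]3CC=CC[C@]3(CC(C)=O)[C@@H](C(=O)OCc4ccccc4)[C@H]12
F9 | step 9 | enol triflate: as F8 with C8 2-(trifluoromethylsulfonyloxy)prop-2-enyl | CC1C(=O)O[C@]2(CCC3OCCO3)[C@@H]3CC=CC[C@]3(CC(=C)OS(=O)(=O)C(F)(F)F)[C@@H](C(=O)OCc4ccccc4)[C@H]12
F10 | step 9 | 11-ene 16-methylene acetal: ring D closed, C11=C12 and exocyclic C16=C17, ring A open, C3 acetal intact | CC1C(=O)O[C@]2(CCC3OCCO3)[C@@H]3C=C[C@@H]4C[C@]3(CC4=C)[C@@H](C(=O)OCc5ccccc5)[C@H]12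
F11 | step 9 | 16-hydroxy 11-ene acetal: as F10 with 16-OH syn to C14 and 16-methyl, C11=C12 kept | CC1C(=O)O[C@]2(CCC3OCCO3)[C@@H]3C=C[C@@H]4C[C@]3(C[C@@]4(C)O)[C@@H](C(=O)OCc5ccccc5)[C@H]12
F12 | step 9 | 16-hydroxy acetal: as F11 with C11–C12 saturated | CC1C(=O)O[C@]2(CCC3OCCO3)[C@@H]3CC[C@@H]4C[C@]3(C[C@@]4(C)O)[C@@H](C(=O)OCc5ccccc5)[C@H]12
F13 | step 9 | hydroxy aldehyde: as F12 with C10 3-oxopropyl | CC1C(=O)O[C@]2(CCC=O)[C@@H]3CC[C@@H]4C[C@]3(C[C@@]4(C)O)[C@@H](C(=O)OCc5ccccc5)[C@H]12
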